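## Retrosynthetic overview

1. Glaucolide A ⇒ 8‑alcohol **24** (C8–O methacrylate put on last) ⇒ silyl ether **23**.
2. Key disconnection, C13–O: the 13‑acetoxy‑7(11)‑en‑12,6‑olide **23** ⇒ α‑methylene lactone **22** by a Pd(II) oxidative acetoxylation with double‑bond transposition (new).
3. **22** ⇒ acyclic epoxy aldehyde / 2‑(bromomethyl)enoate **20**: an indium Barbier reaction closes the ten‑membered carbocycle (C6–C7), then the γ‑lactone (C12–O6) forms.
4. Stereocentres come from C–O chemistry: C4/C5 by Sharpless epoxidation, C8 by D‑proline α‑aminoxylation, C10 from (R)‑linalool, C6 by chelation in the ring closure.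
5. Carbons: (R)‑linalool (C1, C2, C7–C10, C14) + C5 chloride **3** (C3–C6, C15) + methyl acrylate (C11–C13). Ring order: epoxide (step 9) → carbocycle and lactone (step 12) → butenolide unsaturation (step 13).

Assumptions: locants C1–C15 in comments and in the macrocycle names are germacranolide numbering of the target (C6 lactone CH–O, C8 ester carbinol, C10 tertiary acetate carbon, C12 lactone C=O, C13 CH2OAc); (R)‑(−)‑linalool of ≥97% ee and the vitamin A C5 building block **3** are taken as purchasable.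

## Route

Step 1
Reactants: 1 (R)-linalool
Product: 2 (3R)-3-hydroxy-3,7-dimethyloct-6-en-2-one
Conditions: PdCl2 (10 mol%), CuCl (20 mol%), O2 (1 atm), DMF/H2O 7:1, rt
Reagents that add atoms: water, O
Why: Tsuji–Wacker oxidation: Markovnikov hydroxypalladation of the monosubstituted vinyl group gives the methyl ketone, the hindered trisubstituted alkene does not react, and the carbinol stereocentre (later C10) is not touched.

Step 2
Reactants: 2 (3R)-3-hydroxy-3,7-dimethyloct-6-en-2-one; 3 (2E)-4-chloro-3-methylbut-2-en-1-yl acetate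
Product: 6 (2E,7R)-7-acetoxy-3,7,11-trimethyl-6-oxododeca-2,10-dien-1-yl acetate, via dilithium dianion 4 (not isolated), via lithium alkoxide 5 (not isolated)
Conditions: LDA (2.2 equiv), THF, −78 °C; 3, DMPU, −78 → 0 °C; Ac2O (3 equiv), 0 °C → rt
Reagents that add atoms: acetic anhydride, CC(=O)OC(C)=O
Why: Dianion (alkoxide/kinetic enolate) SN2 allylation: the ketone can enolise only toward CH3 because the other α‑carbon is quaternary, so the C2–C3 bond forms regiospecifically with the E‑alkene retained, and the Ac2O quench acetylates the tertiary lithium alkoxide (and restores any acetate lost from C6–O).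

Step 3
Reactants: 6 (2E,7R)-7-acetoxy-3,7,11-trimethyl-6-oxododeca-2,10-dien-1-yl acetate
Product: 8 (2E,7R)-7-acetoxy-3,7-dimethyl-6,10-dioxodec-2-en-1-yl acetate, via ozonide 7 (not isolated)
Conditions: O3 (1.0 equiv, Sudan III end point), CH2Cl2, −78 °C; Me2S, −78 °C → rt
Reagents that add atoms: ozone, [O-][O+]=O
Why: Chemoselective ozonolysis: the electron‑rich isopropylidene alkene is cleaved much faster than the trisubstituted alkene deactivated by its allylic acetate (the geranyl acetate pattern), and reductive work‑up gives the C7 aldehyde.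

Step 4
Reactants: 8 (2E,7R)-7-acetoxy-3,7-dimethyl-6,10-dioxodec-2-en-1-yl acetate
Product: 11 (2E,7R,9S)-7-acetoxy-9,10-dihydroxy-3,7-dimethyl-6-oxodec-2-en-1-yl acetate, via aminooxy aldehyde 9 (not isolated), via aminooxy alcohol 10 (not isolated)
Conditions: D‑proline (20 mol%), PhNO (1.1 equiv, slow addition), DMSO, rt; NaBH4, MeOH, −40 °C; CuSO4·5H2O (30 mol%), MeOH, 0 °C → rt
Reagents that add atoms: nitrosobenzene, O=Nc1ccccc1
Why: Proline‑catalysed enantioselective α‑aminoxylation (O‑nitroso aldol): the D‑proline enamine attacks the nitroso oxygen on the face fixed by the carboxylic acid hydrogen bond and so sets the C8–O bond as 8S under catalyst control; NaBH4 at −40 °C reduces only the aldehyde and Cu(II) cleaves the N–O bond.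

Step 5
Reactants: 11 (2E,7R,9S)-7-acetoxy-9,10-dihydroxy-3,7-dimethyl-6-oxodec-2-en-1-yl acetate
Product: 12 (2E,7R,9S)-7-acetoxy-3,7-dimethyl-6-oxo-9,10-bis(triethylsilyloxy)dec-2-en-1-yl acetate
Conditions: TESCl (2.5 equiv), imidazole (4 equiv), DMAP (cat.), DMF, 0 °C → rt
Reagents that add atoms: chlorotriethylsilane, CC[Si](Cl)(CC)CC
Why: Standard silyl ether formation on both hydroxyls; no stereocentre is involved.

Step 6
Reactants: 12 (2E,7R,9S)-7-acetoxy-3,7-dimethyl-6-oxo-9,10-bis(triethylsilyloxy)dec-2-en-1-yl acetate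
Product: 14 (2E,7R,9S)-7-acetoxy-3,7-dimethyl-6,10-dioxo-9-(triethylsilyloxy)dec-2-en-1-yl acetate, via alkoxysulfonium chloride 13 (not isolated)
Conditions: (COCl)2 (3 equiv), DMSO (6 equiv), CH2Cl2, −78 → −35 °C; Et3N, −78 °C → rt
Reagents that add atoms: none
Why: Swern oxidation with selective oxidative desilylation of the primary TES ether (the secondary TES ether is inert) gives the α‑silyloxy aldehyde directly; the low temperature protects the C8 centre from epimerisation.

Step 7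
Reactants: 14 (2E,7R,9S)-7-acetoxy-3,7-dimethyl-6,10-dioxo-9-(triethylsilyloxy)dec-2-en-1-yl acetate; 15 methyl acrylate
Product: 16 methyl (4S,6R,10E)-6,12-diacetoxy-3-hydroxy-6,10-dimethyl-2-methylidene-7-oxo-4-(triethylsilyloxy)dodec-10-enoate (C3 epimers)
Conditions: methyl acrylate (10 equiv), DABCO (1 equiv), MeOH (3 equiv), rt, 3–4 d
Reagents that add atoms: none
Why: Morita–Baylis–Hillman reaction of the inductively activated α‑silyloxy aldehyde brings in C11–C13; the new carbinol centre (C7) forms as a mixture, which does not matter because C7 becomes sp2 in step 11.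

Step 8
Reactants: 16 methyl (4S,6R,10E)-6,12-diacetoxy-3-hydroxy-6,10-dimethyl-2-methylidene-7-oxo-4-(triethylsilyloxy)dodec-10-enoate (C3 epimers)
Product: 17 methyl (4S,6R,10E)-6-acetoxy-3,12-dihydroxy-6,10-dimethyl-2-methylidene-7-oxo-4-(triethylsilyloxy)dodec-10-enoate (C3 epimers)
Conditions: K2CO3 (0.2 equiv), MeOH, 0 °C
Reagents that add atoms: none
Why: Zemplén‑type methanolysis removes the unhindered primary allylic acetate while the tertiary α‑ketol acetate, the methyl ester and the secondary TES ether survive.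

Step 9
Reactants: 17 methyl (4S,6R,10E)-6-acetoxy-3,12-dihydroxy-6,10-dimethyl-2-methylidene-7-oxo-4-(triethylsilyloxy)dodec-10-enoate (C3 epimers)
Product: 18 methyl (4S,6R)-6-acetoxy-3-hydroxy-9-[(2R,3R)-3-(hydroxymethyl)-2-methyloxiran-2-yl]-6-methyl-2-methylidene-7-oxo-4-(triethylsilyloxy)nonanoate (C3 epimers)
Conditions: Ti(OiPr)4 (1.0 equiv), D‑(−)‑diethyl tartrate (1.2 equiv), t‑BuOOH (2 equiv), 4 Å MS, CH2Cl2, −20 °C
Reagents that add atoms: tert-butyl hydroperoxide, CC(C)(C)OO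
Why: Sharpless asymmetric epoxidation: the Ti/D‑(−)‑tartrate complex delivers oxygen to one face of the E‑allylic alcohol and sets the (4R,5R)‑epoxide under reagent control; the electron‑poor acrylate alkene is not epoxidised.

Step 10
Reactants: 18 methyl (4S,6R)-6-acetoxy-3-hydroxy-9-[(2R,3R)-3-(hydroxymethyl)-2-methyloxiran-2-yl]-6-methyl-2-methylidene-7-oxo-4-(triethylsilyloxy)nonanoate (C3 epimers)
Product: 19 methyl (4S,6R)-6-acetoxy-9-[(2R,3S)-3-formyl-2-methyloxiran-2-yl]-3-hydroxy-6-methyl-2-methylidene-7-oxo-4-(triethylsilyloxy)nonanoate (C3 epimers)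
Conditions: TEMPO (10 mol%), PhI(OAc)2 (1.1 equiv), CH2Cl2, rt
Reagents that add atoms: none
Why: TEMPO/PhI(OAc)2 oxidation is selective for the primary alcohol over the deactivated secondary Baylis–Hillman alcohol and gives the epoxy aldehyde without touching the epoxide stereocentres.

Step 11
Reactants: 19 methyl (4S,6R)-6-acetoxy-9-[(2R,3S)-3-formyl-2-methyloxiran-2-yl]-3-hydroxy-6-methyl-2-methylidene-7-oxo-4-(triethylsilyloxy)nonanoate (C3 epimers)
Product: 20 methyl (2Z,4S,6R)-6-acetoxy-2-(bromomethyl)-9-[(2R,3S)-3-formyl-2-methyloxiran-2-yl]-6-methyl-7-oxo-4-(triethylsilyloxy)non-2-enoate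
Conditions: NBS (1.3 equiv), Me2S (1.5 equiv), CH2Cl2, −20 → 0 °C
Reagents that add atoms: N-bromosuccinimide, O=C1CCC(=O)N1Br
Why: Corey–Kim‑type SN2′ bromination of the Baylis–Hillman alcohol (alkoxysulfonium formation, then bromide attack at the CH2 terminus) gives the thermodynamic (Z)‑2‑(bromomethyl)enoate from both C7 epimers; aldehyde and epoxide are inert.

Step 12
Reactants: 20 methyl (2Z,4S,6R)-6-acetoxy-2-(bromomethyl)-9-[(2R,3S)-3-formyl-2-methyloxiran-2-yl]-6-methyl-7-oxo-4-(triethylsilyloxy)non-2-enoate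
Product: 22 (4R,5R,6S,8S,10R)-10-acetoxy-4,5-epoxy-1-oxo-8-(triethylsilyloxy)germacr-11(13)-en-12,6-olide (7ξ), via hydroxy ester 21 (not isolated)
Conditions: In powder (3 equiv), THF/H2O 3:1, 2 mM, rt; PPTS (cat.), PhH, 50 °C
Reagents that add atoms: none
Why: Intramolecular indium Barbier 2‑(alkoxycarbonyl)allylation at high dilution closes the ten‑membered ring at C6–C7 on the aldehyde (allylindium leaves the hindered ketone alone) through a transition state in which indium chelates the aldehyde and epoxide oxygens, which gives the 5,6‑syn (6S) carbinol; PPTS then lactonises it onto the methyl ester, and the new C7 centre is erased in step 13.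

Step 13
Reactants: 22 (4R,5R,6S,8S,10R)-10-acetoxy-4,5-epoxy-1-oxo-8-(triethylsilyloxy)germacr-11(13)-en-12,6-olide (7ξ)
Product: 23 (4R,5R,6S,8S,10R)-10,13-diacetoxy-4,5-epoxy-1-oxo-8-(triethylsilyloxy)germacr-7(11)-en-12,6-olide
Conditions: Pd(OAc)2 (10 mol%), 4,5‑diazafluoren‑9‑one (10 mol%), 1,4‑benzoquinone (2 equiv), NaOAc (0.5 equiv), AcOH (10 equiv), 1,4‑dioxane, 45 °C
Reagents that add atoms: acetic acid, CC(=O)O
Why: Proposed new method: Pd(II) binds the strained, s‑cis‑locked exocyclic acrylate, acetate adds to the unhindered CH2 (C13) with Michael regiochemistry to give a C11 palladium enolate, and syn β‑hydride elimination of the ring‑fusion H7 (preferred over the C13 hydrogens because it gives the conjugated tetrasubstituted butenolide) forms the C13–OAc bond and the 7(11)‑alkene while benzoquinone reoxidises Pd(0), the alternative C7–H cleavage to a 2‑acyl‑π‑allyl followed by acetate attack at the CH2 terminus leading to the same product; the closest known reaction types are Pd(II)/benzoquinone allylic C–H acetoxylation of terminal and 1,1‑disubstituted alkenes and the Heck arylation of α‑methylene‑γ‑butyrolactones that ends by β‑hydride elimination into the ring.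

Step 14
Reactants: 23 (4R,5R,6S,8S,10R)-10,13-diacetoxy-4,5-epoxy-1-oxo-8-(triethylsilyloxy)germacr-7(11)-en-12,6-olide
Product: 24 (4R,5R,6S,8S,10R)-10,13-diacetoxy-4,5-epoxy-8-hydroxy-1-oxogermacr-7(11)-en-12,6-olide
Conditions: HF·pyridine, pyridine/THF, 0 °C
Reagents that add atoms: none
Why: Fluoride desilylation under buffered conditions spares the epoxide, the acetates and the base‑sensitive butenolide.

Step 15
Reactants: 24 (4R,5R,6S,8S,10R)-10,13-diacetoxy-4,5-epoxy-8-hydroxy-1-oxogermacr-7(11)-en-12,6-olide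
Product: 25 glaucolide A
Conditions: methacrylic anhydride (2 equiv), DMAP (0.2 equiv), Et3N (3 equiv), CH2Cl2, 0 °C
Reagents that add atoms: methacrylic anhydride, C=C(C)C(=O)OC(=O)C(C)=C
Why: DMAP‑catalysed acyl transfer (Steglich‑type esterification) acylates the only free hydroxyl; 0 °C and short contact avoid enolisation at C6.

## Compound list

1 | (R)-(−)-linalool, (3R)-3,7-dimethylocta-1,6-dien-3-ol | CC(C)=CCC[C@@](C)(O)C=C | starting material
2 | (3R)-3-hydroxy-3,7-dimethyloct-6-en-2-one | CC(C)=CCC[C@@](C)(O)C(C)=O | intermediate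
3 | (2E)-4-chloro-3-methylbut-2-en-1-yl acetate | ClC/C(C)=C/COC(C)=O | starting material
4 | dilithium alkoxide/enolate dianion of 2 | CC(C)=CCC[C@@](C)([O-])C(=C)[O-].[Li+].[Li+] | intermediate (not isolated)
5 | lithium (2E,7R)-1-acetoxy-3,7,11-trimethyl-6-oxododeca-2,10-dien-7-olate | CC(C)=CCC[C@@](C)([O-])C(=O)CC/C(C)=C/COC(C)=O.[Li+] | intermediate (not isolated)
6 | (2E,7R)-7-acetoxy-3,7,11-trimethyl-6-oxododeca-2,10-dien-1-yl acetate | CC(C)=CCC[C@@](C)(OC(C)=O)C(=O)CC/C(C)=C/COC(C)=O | intermediate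
7 | 10,11-ozonide (1,2,4-trioxolane) of 6, mixture at the ring CH | CC1(C)OOC(CC[C@@](C)(OC(C)=O)C(=O)CC/C(C)=C/COC(C)=O)O1 | intermediate (not isolated)
8 | (2E,7R)-7-acetoxy-3,7-dimethyl-6,10-dioxodec-2-en-1-yl acetate | O=CCC[C@@](C)(OC(C)=O)C(=O)CC/C(C)=C/COC(C)=O | intermediate
9 | (2E,7R,9S)-7-acetoxy-3,7-dimethyl-6,10-dioxo-9-(phenylaminooxy)dec-2-en-1-yl acetate | O=C[C@@H](ONc1ccccc1)C[C@@](C)(OC(C)=O)C(=O)CC/C(C)=C/COC(C)=O | intermediate (not isolated)
10 | (2E,7R,9S)-7-acetoxy-10-hydroxy-3,7-dimethyl-6-oxo-9-(phenylaminooxy)dec-2-en-1-yl acetate | OC[C@@H](ONc1ccccc1)C[C@@](C)(OC(C)=O)C(=O)CC/C(C)=C/COC(C)=O | intermediate (not isolated)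
11 | (2E,7R,9S)-7-acetoxy-9,10-dihydroxy-3,7-dimethyl-6-oxodec-2-en-1-yl acetate | OC[C@@H](O)C[C@@](C)(OC(C)=O)C(=O)CC/C(C)=C/COC(C)=O | intermediate
12 | (2E,7R,9S)-7-acetoxy-3,7-dimethyl-6-oxo-9,10-bis(triethylsilyloxy)dec-2-en-1-yl acetate | CC[Si](CC)(CC)OC[C@@H](O[Si](CC)(CC)CC)C[C@@](C)(OC(C)=O)C(=O)CC/C(C)=C/COC(C)=O | intermediate
13 | dimethyl alkoxysulfonium chloride formed at O10 of 12 after loss of the primary TES group | C[S+](C)OC[C@@H](O[Si](CC)(CC)CC)C[C@@](C)(OC(C)=O)C(=O)CC/C(C)=C/COC(C)=O.[Cl-] | intermediate (not isolated)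
14 | (2E,7R,9S)-7-acetoxy-3,7-dimethyl-6,10-dioxo-9-(triethylsilyloxy)dec-2-en-1-yl acetate | O=C[C@@H](O[Si](CC)(CC)CC)C[C@@](C)(OC(C)=O)C(=O)CC/C(C)=C/COC(C)=O | intermediate
15 | methyl acrylate | C=CC(=O)OC | starting material
16 | methyl (4S,6R,10E)-6,12-diacetoxy-3-hydroxy-6,10-dimethyl-2-methylidene-7-oxo-4-(triethylsilyloxy)dodec-10-enoate (C3 epimers) | COC(=O)C(=C)C(O)[C@@H](O[Si](CC)(CC)CC)C[C@@](C)(OC(C)=O)C(=O)CC/C(C)=C/COC(C)=O | intermediate
17 | methyl (4S,6R,10E)-6-acetoxy-3,12-dihydroxy-6,10-dimethyl-2-methylidene-7-oxo-4-(triethylsilyloxy)dodec-10-enoate (C3 epimers) | COC(=O)C(=C)C(O)[C@@H](O[Si](CC)(CC)CC)C[C@@](C)(OC(C)=O)C(=O)CC/C(C)=C/CO | intermediate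
18 | methyl (4S,6R)-6-acetoxy-3-hydroxy-9-[(2R,3R)-3-(hydroxymethyl)-2-methyloxiran-2-yl]-6-methyl-2-methylidene-7-oxo-4-(triethylsilyloxy)nonanoate (C3 epimers) | COC(=O)C(=C)C(O)[C@@H](O[Si](CC)(CC)CC)C[C@@](C)(OC(C)=O)C(=O)CC[C@@]1(C)O[C@@H]1CO | intermediate
19 | methyl (4S,6R)-6-acetoxy-9-[(2R,3S)-3-formyl-2-methyloxiran-2-yl]-3-hydroxy-6-methyl-2-methylidene-7-oxo-4-(triethylsilyloxy)nonanoate (C3 epimers) | COC(=O)C(=C)C(O)[C@@H](O[Si](CC)(CC)CC)C[C@@](C)(OC(C)=O)C(=O)CC[C@@]1(C)O[C@@H]1C=O | intermediate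
20 | methyl (2Z,4S,6R)-6-acetoxy-2-(bromomethyl)-9-[(2R,3S)-3-formyl-2-methyloxiran-2-yl]-6-methyl-7-oxo-4-(triethylsilyloxy)non-2-enoate | COC(=O)/C(CBr)=C/[C@@H](O[Si](CC)(CC)CC)C[C@@](C)(OC(C)=O)C(=O)CC[C@@]1(C)O[C@@H]1C=O | intermediate
21 | methyl (4R,5R,6S,8S,10R)-10-acetoxy-4,5-epoxy-6-hydroxy-1-oxo-8-(triethylsilyloxy)germacr-11(13)-en-12-oate (7ξ) | CC[Si](CC)(CC)O[C@H]1C[C@@](C)(OC(C)=O)C(=O)CC[C@@]2(C)O[C@@H]2[C@@H](O)C1C(=C)C(=O)OC | intermediate (not isolated)
22 | (4R,5R,6S,8S,10R)-10-acetoxy-4,5-epoxy-1-oxo-8-(triethylsilyloxy)germacr-11(13)-en-12,6-olide (7ξ) | CC[Si](CC)(CC)O[C@H]1C[C@@](C)(OC(C)=O)C(=O)CC[C@@]2(C)O[C@@H]2[C@H]2OC(=O)C(=C)C12 | intermediate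
23 | (4R,5R,6S,8S,10R)-10,13-diacetoxy-4,5-epoxy-1-oxo-8-(triethylsilyloxy)germacr-7(11)-en-12,6-olide | CC[Si](CC)(CC)O[C@H]1C[C@@](C)(OC(C)=O)C(=O)CC[C@@]2(C)O[C@@H]2[C@H]2OC(=O)C(COC(C)=O)=C12 | intermediate
24 | (4R,5R,6S,8S,10R)-10,13-diacetoxy-4,5-epoxy-8-hydroxy-1-oxogermacr-7(11)-en-12,6-olide | O[C@H]1C[C@@](C)(OC(C)=O)C(=O)CC[C@@]2(C)O[C@@H]2[C@H]2OC(=O)C(COC(C)=O)=C12 | intermediate
25 | glaucolide A, (4R,5R,6S,8S,10R)-10,13-diacetoxy-4,5-epoxy-8-(methacryloyloxy)-1-oxogermacr-7(11)-en-12,6-olide | C=C(C)C(=O)O[C@H]1C[C@@](C)(OC(C)=O)C(=O)CC[C@@]2(C)O[C@@H]2[C@H]2OC(=O)C(COC(C)=O)=C12 | target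

## Count and risks

Total step count: 15. Longest linear sequence: 15 steps (1 → 25); compounds 3 and 15 are bought.

Steps most likely to fail:

Step 13 (the new Pd(II) acetoxylation with transposition). The electron‑poor alkene may not engage Pd(II), or only isomerisation may occur. The fallback uses known reactions and sets out from 22. The exocyclic methylene is isomerised into the ring with RhCl(PPh3)3 and Et3SiH (catalytic) in toluene at 80 °C to give the 13‑methyl butenolide (4R,5R,6S,8S,10R)-10-acetoxy-4,5-epoxy-1-oxo-8-(triethylsilyloxy)germacr-7(11)-en-12,6-olide F5. Wohl–Ziegler bromination of the C13 methyl (NBS, AIBN, PhCF3, 80 °C) gives the allylic bromide (4R,5R,6S,8S,10R)-10-acetoxy-13-bromo-4,5-epoxy-1-oxo-8-(triethylsilyloxy)germacr-7(11)-en-12,6-olide F6. Displacement with KOAc and 18‑crown‑6 in MeCN comes back to the route at 23.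

Step 12 (ring closure). The risks are the wrong C6 epimer, attack of the allylmetal on the C1 ketone (five‑membered ring) and oligomers. The fallback postpones the epoxide and sets out from 17. TEMPO/PhI(OAc)2 oxidises the allylic alcohol to the enal methyl (4S,6R,10E)-6-acetoxy-3-hydroxy-6,10-dimethyl-2-methylidene-7,12-dioxo-4-(triethylsilyloxy)dodec-10-enoate F2. NBS/Me2S gives methyl (2Z,4S,6R,10E)-6-acetoxy-2-(bromomethyl)-6,10-dimethyl-7,12-dioxo-4-(triethylsilyloxy)dodeca-2,10-dienoate F3. Indium Barbier cyclisation onto the enal and PPTS lactonisation give the 4E‑alkene lactone 10-acetoxy-1-oxo-8-(triethylsilyloxy)germacra-4,11(13)-dien-12,6-olide F4, with C6, C8 and C10 as in 22; here C6 is controlled by the C8 centre on the allylmetal rather than by the epoxide. mCPBA/NaHCO3 in CH2Cl2 at 0 °C then epoxidises the only electron‑rich alkene from its exposed outer face (peripheral attack on the E‑cyclodecene) and comes back at 22.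

Step 1 (Wacker oxidation of linalool). Pd(II) may cyclise the tertiary alcohol onto the trisubstituted alkene. The fallback sets out from 1. Markovnikov oxymercuration–demercuration of the less hindered vinyl group (Hg(OAc)2, THF/H2O; then NaBH4, NaOH) gives (3R)-3,7-dimethyloct-6-ene-2,3-diol F1 as C2 epimers. Oxidation of the secondary alcohol only (TEMPO/NaOCl or Dess–Martin periodinane) comes back at 2.

## Further compounds

F1 | step 1 | (3R)-3,7-dimethyloct-6-ene-2,3-diol (C2 epimers) | CC(C)=CCC[C@@](C)(O)C(C)O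
F2 | step 12 | methyl (4S,6R,10E)-6-acetoxy-3-hydroxy-6,10-dimethyl-2-methylidene-7,12-dioxo-4-(triethylsilyloxy)dodec-10-enoate (C3 epimers) | COC(=O)C(=C)C(O)[C@@H](O[Si](CC)(CC)CC)C[C@@](C)(OC(C)=O)C(=O)CC/C(C)=C/C=O
F3 | step 12 | methyl (2Z,4S,6R,10E)-6-acetoxy-2-(bromomethyl)-6,10-dimethyl-7,12-dioxo-4-(triethylsilyloxy)dodeca-2,10-dienoate | COC(=O)/C(CBr)=C/[C@@H](O[Si](CC)(CC)CC)C[C@@](C)(OC(C)=O)C(=O)CC/C(C)=C/C=O
F4 | step 12 | 10-acetoxy-1-oxo-8-(triethylsilyloxy)germacra-4E,11(13)-dien-12,6-olide with C6, C8 and C10 as in 22 (7ξ) | CC[Si](CC)(CC)O[C@H]1C[C@@](C)(OC(C)=O)C(=O)CC/C(C)=C/[C@H]2OC(=O)C(=C)C12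
F5 | step 13 | (4R,5R,6S,8S,10R)-10-acetoxy-4,5-epoxy-1-oxo-8-(triethylsilyloxy)germacr-7(11)-en-12,6-olide | CC[Si](CC)(CC)O[C@H]1C[C@@](C)(OC(C)=O)C(=O)CC[C@@]2(C)O[C@@H]2[C@H]2OC(=O)C(C)=C12
F6 | step 13 | (4R,5R,6S,8S,10R)-10-acetoxy-13-bromo-4,5-epoxy-1-oxo-8-(triethylsilyloxy)germacr-7(11)-en-12,6-olide | CC[Si](CC)(CC)O[C@H]1C[C@@](C)(OC(C)=O)C(=O)CC[C@@]2(C)O[C@@H]2[C@H]2OC(=O)C(CBr)=C12
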